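Cedar runs for 15 min and oak for 8.0 min, from the same charges.

- cedar: starting material 13 mM; reagent 26.0 mM; second substrate 26.0 mM; protic impurity 13.0 mM; catalyst 7.1 µM; time 15 min
- oak: starting material 13 mM; reagent 26.0 mM; second substrate 26.0 mM; protic impurity 13.0 mM; catalyst 7.1 µM; time 8.0 min

    second substrate + protic impurity → quenched substrate (k1 = 1.1 /M/s)
    second substrate + reagent + catalyst → catalyst + second product (k2 = 7600 /M²/s)
    starting material + reagent + catalyst ⇌ catalyst + target (K3 = 19 /M, k3 = 29000 /M²/s)

- which of these there is most of at the end, counted by the starting material in it, cedar (target / starting material)
- which of these there is most of at the end, counted by the starting material in it, oak (target / starting material)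
- amount of the one of these that there is most of at the end, in percent of the starting material charged, cedar
- amount of the one of these that there is most of at the end, in percent of the starting material charged, oak

What holds the starting material back? With reagent as charged, the target equilibrium relaxes with a half-life of 0.714 min, shorter than oak's time, so I treat it as a quasi-equilibrium. Call the equilibrium constant K and the free reagent R. The share of starting material is then one over one plus K times R.

And R? It is the reagent charge less what target and second product have taken.

How much second product? The quench of second substrate by protic impurity has a half-life of 0.808 min, against 8.23 min for the catalysed side step. So I let the quench go first, and for the side step I count a surplus of second substrate, S, of 13.0 mM.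

At what rate does S react? Take R at its charge for a first target of 4.30 mM; with R as the charge less this target, the pseudo-first-order constant of the side step is 0.0703 /min. For cedar I then reckon 8.47 mM of second product.

But that first target ignored second product, didn't it? Yes, so the answer goes back in. R falls to 13.2 mM, target to 2.61 mM, and the free reagent at the end, charge less target less second product, comes to 14.9 mM in cedar. So I expect cedar to end with starting material at 77.9%.

And oak? I reckon second product at 5.59 mM, and the same two rounds, through 16.1 mM, give R of 17.4 mM. So I expect oak to end with starting material at 75.2%.

The forecast gives starting material at 77% in cedar and starting material at 75% in oak, holding that “target simply tracks the free reagent”.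

The simulation gives starting material at 77.4% in cedar and starting material at 75.0% in oak.

Cedar has not come to rest at 15.0 min: its slowest mode still has a half-life of 11.0 min, and second substrate stands at 19.5% of its charge. My ledger leaves 4.53 mM of the surplus unspent. Taken from 14.9 mM, with reagent returned by target not counted, that puts R at 10.4 mM and starting material at 83.5%. At 150 min cedar stands at 83.0% starting material, with second product at 13.0 mM and target down from 22.6% to 17.0%.

Now the neighbour of cedar charged with 100 mM of reagent. Target of 8.52 mM and second product of 12.8 mM leave R at 78.6 mM, so starting material should be 40.1%. The simulation gives 40.0%, with target holding most at 60.0%, a different winner from cedar's starting material.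

(Its constants are made up, and the outcome is calculated.)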